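# Pestalone F by a dithiane anion / aryne / formamide three-component coupling: synthesis proposal

## The problem

Pestalone F is an achiral benzophenone. Its carbonyl carbon joins C1 of ring A (C2 OH, C3 Cl, C4 CH3, C5 H, C6 OCH3) to C1' of ring B (C2' CHO, C3' OH, C4' H, C5' OH, C6' prenyl), so both aryl–carbonyl bonds stand between two ortho substituents. There is no stereocentre, and the whole difficulty is regiochemical. Each ring carries five different substituents. In ring B the ketone sits at C1', meta to both oxygens, where neither Friedel–Crafts acylation nor oxygen-directed metalation would place it.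

Several groups forbid rough treatment. The ortho-formyl diaryl ketone rearranges to a phthalide under base and condenses with amines. The prenyl group next to the C5' phenol closes to a chroman in strong acid and rules out hydrogenation and electrophilic oxidants. The aryl chloride rules out hydrogenolysis, and three phenols must be freed without touching the C6 methyl ether. A short route must also deliver the ketone and the aldehyde at their final oxidation levels.

The feature that allows this is the sequence C1' (ketone carbon), C2' (formyl carbon), C3' (oxygen) on adjacent ring atoms. This is the pattern left when a nucleophile adds to the remote carbon of a 3-alkoxyaryne and an electrophile is taken up at the carbon next to oxygen.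

## Retrosynthesis

**21 to 20.** The three phenolic O–H bonds of target 21 are traced back to methoxymethyl (MOM) ethers in keto aldehyde 20. MOM is preferred to benzyl (hydrogenolysis would reduce the prenyl group and the C–Cl bond), to silyl (a silyl ether next to an aryllithium migrates from O to C) and to methyl (cleavage would not spare the C6 methoxy group). The forward step must free three phenols in dilute acid without protonating the prenyl double bond.

**20 to 19.** The ketone C=O is traced back to the two C–S bonds of 1,3-dithiane 19. The dithiane keeps the ketone away from the neighbouring formyl group while that group is introduced, and it is what makes the ketone carbon a nucleophile one step earlier. The forward step must be a neutral hydrolysis that leaves the alkene, aldehyde and acetals alone.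

**19 to 7, 13 and 14.** Two C–C bonds are cut together: ketone carbon–C1' and C2'–CHO. This gives the ring A dithiane 7, the ring B triflate 13 (as the source of aryne 16) and N,N-dimethylformamide 14. The neighbouring cut, a ring B aryl anion at C1' adding to a ring A aldehyde, would need a ring B piece already metalated meta to both oxygens and already formylated at C2', which costs many more steps. The aryne cut instead uses the position pattern of the ring and reduces both halves to tri- and tetrasubstituted benzenes. The forward step must add carbon at C1', not C2', and must favour the carbanion over the base that generates the aryne.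

**7 to 6, then 4 and 5.** The MOM O–C bond of 7 and then the two C–S bonds of phenol dithiane 6 are cut, giving salicylaldehyde 4 and propane-1,3-dithiol 5. The thioacetal is made on the free phenol so that no MOM ether meets a Lewis acid and a thiol.

**4 to 2 to 1.** The C1–CHO bond is cut by ortho-formylation of chlorophenol 2, whose only free ortho position is the one required. The C3–Cl bond is cut by ortho-chlorination of commercial 3-methoxy-5-methylphenol 1. Chlorinating first turns the later formylation into a reaction with a single possible site.

**13 to 12, then 9 and 10, then 8.** The S–O bond of triflate 13 leads to phenol 12. The C6'–CH2 bond leads to 3,5-bis(methoxymethoxy)phenol 9 and prenyl bromide 10; the two ortho positions of 9 are equivalent, so C-prenylation has only one ortho outcome. The two MOM O–C bonds lead to phloroglucinol 8, whose three hydroxyls are equivalent.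

## Roads not taken

**Alternative 1:** Ring B would be built around an existing ring A–carbinol bond. A thermal [4+2] cycloaddition of the racemic alkynoate methyl 4-[(tert-butyldimethylsilyl)oxy]-4-[3-chloro-6-methoxy-2-(methoxymethoxy)-4-methylphenyl]but-2-ynoate A1 with the diene 1-methoxy-7-methyl-1,3-bis(trimethylsilyloxy)octa-1,3,6-triene A2 forms C1'–C6' and C2'–C3'. Loss of methanol then gives the benzoate A3.
- Merits: the substitution pattern of ring B follows from the polarity of diene and dienophile, so no aromatic substitution has to be steered. The crowded aryl–carbon bond is never made by joining two hindered arenes. In these two respects it is better than the chosen plan.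
- Weak points: both carbonyl carbons arrive at the wrong oxidation level. The ester of A3 must be reduced to the aldehyde and the carbinol oxidised to the ketone, with two free phenols to protect in between, and the freed benzylic alcohol can lactonise onto the ester. The cycloaddition of an internal, branched alkynoate with a terminally substituted, moisture-sensitive diene is slow.
- Comparison: the chosen plan sets against its less certain coupling a two-step endgame with no redox corrections and a route several steps shorter.

**Alternative 2:** The cut is at C1 of ring A. The aryne released by CsF from 4-chloro-3-(methoxymethoxy)-5-methyl-2-(trimethylsilyl)phenyl trifluoromethanesulfonate A4 would take up the caesium salt (from Cs2CO3) of 2-(dimethoxymethyl)-3,5-bis(methoxymethoxy)-6-(3-methylbut-2-en-1-yl)benzoic acid A5. Oxygen adds at C6 and the C1 carbanion captures the acyl carbon, giving hydroxy ketone A6, which still needs O-methylation at C6.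
- Merits: insertion of arynes into carboxylic acids to give ortho-hydroxyaryl ketones is a known reaction type, the fluoride conditions are mild and the ketone is formed directly. In precedent this road is stronger than the chosen one.
- Weak points: it moves the hard part into the building blocks. A5 carries three contiguous carbon substituents with the carboxyl again meta to both oxygens, and A4 is a pentasubstituted silyl triflate; each needs a long preparation. The acyl shift must occur at a doubly ortho-substituted carboxyl carbon, where simple O-arylation can win.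
- Comparison: the chosen plan offers two fragments of three and four steps from commercial phenols, and a fallback in known chemistry if the new coupling fails.

**Alternative 3:** Ring B would be folded from a chain. Under mild base the diketo-dioxinone 6-{5-[(tert-butyldimethylsilyl)oxy]-5-[3-chloro-6-methoxy-2-(methoxymethoxy)-4-methylphenyl]-3-(3-methylbut-2-en-1-yl)-2,4-dioxopentyl}-2,2-dimethyl-4H-1,3-dioxin-4-one A7 closes by aldol attack of the dioxinone alpha carbon (C2') on the C1' ketone. Dehydration and enolisation give the benzodioxinone A8.
- Merits: all ring B substituents are encoded in the chain and the conditions are mild.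
- Weak points: A7 needs several Claisen-type acylations with a hindered alpha-silyloxy acyl unit and a prenylation between two ketones. The aldol must select the more crowded of two ketones and beat O-cyclisation to a pyranone. A8 again needs reduction of the masked carboxyl to the aldehyde and oxidation of the carbinol.
- Comparison: this is the longest of the four roads. It is better than the chosen plan only in avoiding any aromatic regiochemistry question, which the chosen plan answers with symmetric or singly open substrates (8, 9, 2).

Key step: step 8

## Route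

Remark: organolithium and magnesium intermediates are written as monomeric species; compound 18 is racemic at its hemiaminal carbon, which becomes the formyl carbon on work-up.

Step 1
Reactants: 1 3-methoxy-5-methylphenol
Product: 2 2-chloro-5-methoxy-3-methylphenol
Conditions: SO2Cl2 (1.0 equiv), 2,2,6,6-tetramethylpiperidine (cat.), toluene, 0 °C → rt
Reagents that add atoms: sulfuryl chloride, O=S(=O)(Cl)Cl
Why: Amine-catalysed ortho-chlorination of a phenol (electrophilic aromatic substitution through an N-chloroamine hydrogen-bonded to the OH) delivers chlorine ortho to the hydroxyl; of the two ortho carbons the one para to OCH3 and next to CH3 is more activated and less crowded than the one between the two oxygens.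

Step 2
Reactants: 2 2-chloro-5-methoxy-3-methylphenol
Product: 4 3-chloro-2-hydroxy-6-methoxy-4-methylbenzaldehyde, via magnesium salicyl alkoxide 3 (not isolated)
Conditions: MgCl2, Et3N, paraformaldehyde, MeCN, reflux; aq HCl work-up
Reagents that add atoms: formaldehyde (as paraformaldehyde), C=O
Why: Magnesium-mediated ortho-formylation of a phenol: the magnesium phenoxide delivers formaldehyde to the only free ortho carbon, and alkoxide 3 is oxidised in the flask by hydride transfer to a second formaldehyde; chlorine blocks the other ortho site, so a single regioisomer can form.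

Step 3
Reactants: 4 3-chloro-2-hydroxy-6-methoxy-4-methylbenzaldehyde; 5 propane-1,3-dithiol
Product: 6 2-(3-chloro-2-hydroxy-6-methoxy-4-methylphenyl)-1,3-dithiane
Conditions: BF3·OEt2, CH2Cl2, 0 °C → rt
Reagents that add atoms: none
Why: Lewis-acid-catalysed dithioacetalisation of an aldehyde; it is run on the free phenol so that no MOM acetal is exposed to BF3 and thiol.

Step 4
Reactants: 6 2-(3-chloro-2-hydroxy-6-methoxy-4-methylphenyl)-1,3-dithiane
Product: 7 2-[3-chloro-6-methoxy-2-(methoxymethoxy)-4-methylphenyl]-1,3-dithiane
Conditions: MOMCl, i-Pr2NEt, CH2Cl2, 0 → 40 °C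
Reagents that add atoms: chloromethyl methyl ether, COCCl
Why: O-Alkylation of an acidic ortho-chlorophenol with MOMCl (Williamson-type etherification); the phenol oxygen is far more nucleophilic than the thioacetal sulfurs and an amine base does not touch the dithiane C–H.

Step 5
Reactants: 8 phloroglucinol
Product: 9 3,5-bis(methoxymethoxy)phenol
Conditions: MOMCl (2.0 equiv), i-Pr2NEt, DMF–CH2Cl2, 0 °C → rt; chromatography
Reagents that add atoms: chloromethyl methyl ether, COCCl
Why: Statistical O-alkylation of a triol whose three hydroxyls are equivalent, so only the degree of alkylation has to be controlled; the mono- and tris-ethers differ enough in polarity and acidity to be separated.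

Step 6
Reactants: 9 3,5-bis(methoxymethoxy)phenol; 10 1-bromo-3-methylbut-2-ene
Product: 12 3,5-bis(methoxymethoxy)-2-(3-methylbut-2-en-1-yl)phenol, via sodium phenoxide 11 (not isolated)
Conditions: NaH, toluene, 0 °C; then 10, 0 °C → rt
Reagents that add atoms: none
Why: ortho-C-Alkylation of a sodium phenoxide in a non-polar solvent: the tight Na–O ion pair shields oxygen and guides the allylic bromide to the ortho carbon through a cyclic transition state; the two ortho carbons of 11 are equivalent, so one ortho C-prenyl isomer is expected beside separable O-prenyl ether.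

Step 7
Reactants: 12 3,5-bis(methoxymethoxy)-2-(3-methylbut-2-en-1-yl)phenol
Product: 13 3,5-bis(methoxymethoxy)-2-(3-methylbut-2-en-1-yl)phenyl trifluoromethanesulfonate
Conditions: PhNTf2, Et3N, DMAP (cat.), CH2Cl2, rt
Reagents that add atoms: N-phenylbis(trifluoromethanesulfonimide), O=S(=O)(N(c1ccccc1)S(=O)(=O)C(F)(F)F)C(F)(F)F
Why: O-Sulfonylation of a phenol with a mild triflyl transfer reagent that sets free no triflic acid, so the MOM acetals and the prenyl double bond are not endangered.

Step 8
Reactants: 7 2-[3-chloro-6-methoxy-2-(methoxymethoxy)-4-methylphenyl]-1,3-dithiane; 13 3,5-bis(methoxymethoxy)-2-(3-methylbut-2-en-1-yl)phenyl trifluoromethanesulfonate; 14 N,N-dimethylformamide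
Product: 19 2-{2-[3-chloro-6-methoxy-2-(methoxymethoxy)-4-methylphenyl]-1,3-dithian-2-yl}-4,6-bis(methoxymethoxy)-3-(3-methylbut-2-en-1-yl)benzaldehyde, via lithiated dithiane 15 (not isolated), via aryne 16 (not isolated), via aryllithium 17 (not isolated), via lithium hemiaminal alkoxide 18 (not isolated)
Conditions: 7 (1.5 equiv), n-BuLi, THF, −78 → −20 °C; LiTMP (lithium 2,2,6,6-tetramethylpiperidide, 1.2 equiv), −78 °C; 13 added slowly, −78 → −40 °C; then 14 (excess), −78 → 0 °C; H2O
Reagents that add atoms: none
Why: Proposed new method: n-BuLi, guided by the two ortho oxygens, removes the dithiane C2–H of 7 to give the acyl anion equivalent 15, and lithium 2,2,6,6-tetramethylpiperidide removes the C2' hydrogen of 13, the most acidic ring proton because it lies between the triflate and the C3' OMOM group, after which loss of LiOSO2CF3 gives aryne 16. Carbanion 15 adds to C1' and leaves aryllithium 17 at C2', held by the C3' acetal oxygen; DMF acylates 17 to alkoxide 18, which collapses to aldehyde 19 on aqueous work-up. The closest known reaction types are aryne generation from aryl triflates with hindered lithium amides and the carbometalation of 3-alkoxyarynes by organolithium or Grignard reagents with electrophilic trapping of the ortho-metalated arene; a 2-aryl-2-lithio-1,3-dithiane has not been shown as the carbon nucleophile in this mode. No ring is closed and no stereocentre is formed. The step needs regioselective addition: the inductively withdrawing C3' oxygen polarises the aryne so that the nucleophile enters at the remote C1' and negative charge builds up at C2' beside oxygen, a bias expected to outweigh the steric demand of the C6' prenyl group. It also needs the aryne to choose the carbanion over the base: the tetramethylpiperidide is taken in place of the diisopropylamide because it and its amine add to arynes only slowly, and 15 is present in excess while 13 is fed in slowly. Metalation at C4' between the two OMOM groups is reversible with an amide base and leads nowhere, whereas metalation at C2' is drained by irreversible loss of triflate; ring A cannot form an aryne of its own because its chlorine has no ortho hydrogen.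

Step 9
Reactants: 19 2-{2-[3-chloro-6-methoxy-2-(methoxymethoxy)-4-methylphenyl]-1,3-dithian-2-yl}-4,6-bis(methoxymethoxy)-3-(3-methylbut-2-en-1-yl)benzaldehyde
Product: 20 2-[3-chloro-6-methoxy-2-(methoxymethoxy)-4-methylbenzoyl]-4,6-bis(methoxymethoxy)-3-(3-methylbut-2-en-1-yl)benzaldehyde
Conditions: MeI (excess), CaCO3, MeCN–H2O, 45 °C
Reagents that add atoms: water, O
Why: Alkylative hydrolysis of a 1,3-dithiane: S-methylation, ring opening to a diaryl-stabilised thionium ion and capture by water, with CaCO3 taking up HI; the medium is neutral and free of heavy-metal or halonium electrophiles, so the prenyl alkene, the aldehyde and the MOM acetals should be untouched.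

Step 10
Reactants: 20 2-[3-chloro-6-methoxy-2-(methoxymethoxy)-4-methylbenzoyl]-4,6-bis(methoxymethoxy)-3-(3-methylbut-2-en-1-yl)benzaldehyde
Product: 21 pestalone F, 2-(3-chloro-2-hydroxy-6-methoxy-4-methylbenzoyl)-4,6-dihydroxy-3-(3-methylbut-2-en-1-yl)benzaldehyde
Conditions: HCl (0.5 M), MeOH–THF, rt → 35 °C; aqueous work-up
Reagents that add atoms: none
Why: Acid-catalysed transacetalisation of the three MOM ethers to dimethoxymethane; acetal oxygens are protonated far more readily than a trisubstituted alkene, so dilute acid near room temperature should free the phenols without closing the C5' phenol onto the prenyl group, and the two MOM groups ortho to carbonyls leave fastest through hydrogen-bond assistance.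

## Compound list

1 | 3-methoxy-5-methylphenol | COc1cc(C)cc(O)c1 | starting material
2 | 2-chloro-5-methoxy-3-methylphenol | COc1cc(C)c(Cl)c(O)c1 | intermediate
3 | magnesium 2-chloro-5-methoxy-3-methyl-6-(oxidomethyl)phenolate (cyclic chelate, not isolated) | COc1cc(C)c(Cl)c2O[Mg]OCc12 | intermediate
4 | 3-chloro-2-hydroxy-6-methoxy-4-methylbenzaldehyde | COc1cc(C)c(Cl)c(O)c1C=O | intermediate
5 | propane-1,3-dithiol | SCCCS | starting material
6 | 2-(3-chloro-2-hydroxy-6-methoxy-4-methylphenyl)-1,3-dithiane | COc1cc(C)c(Cl)c(O)c1C1SCCCS1 | intermediate
7 | 2-[3-chloro-6-methoxy-2-(methoxymethoxy)-4-methylphenyl]-1,3-dithiane | COCOc1c(Cl)c(C)cc(OC)c1C1SCCCS1 | intermediate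
8 | phloroglucinol (benzene-1,3,5-triol) | Oc1cc(O)cc(O)c1 | starting material
9 | 3,5-bis(methoxymethoxy)phenol | COCOc1cc(O)cc(OCOC)c1 | intermediate
10 | 1-bromo-3-methylbut-2-ene | CC(C)=CCBr | starting material
11 | sodium 3,5-bis(methoxymethoxy)phenolate (not isolated) | [Na+].[O-]c1cc(OCOC)cc(OCOC)c1 | intermediate
12 | 3,5-bis(methoxymethoxy)-2-(3-methylbut-2-en-1-yl)phenol | COCOc1cc(O)c(CC=C(C)C)c(OCOC)c1 | intermediate
13 | 3,5-bis(methoxymethoxy)-2-(3-methylbut-2-en-1-yl)phenyl trifluoromethanesulfonate | COCOc1cc(OCOC)c(CC=C(C)C)c(OS(=O)(=O)C(F)(F)F)c1 | intermediate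
14 | N,N-dimethylformamide | CN(C)C=O | starting material
15 | {2-[3-chloro-6-methoxy-2-(methoxymethoxy)-4-methylphenyl]-1,3-dithian-2-yl}lithium (not isolated) | [Li]C1(SCCCS1)c1c(OC)cc(C)c(Cl)c1OCOC | intermediate
16 | 3,5-bis(methoxymethoxy)-6-(3-methylbut-2-en-1-yl)-1,2-didehydrobenzene (aryne, not isolated) | COCOC1=CC(OCOC)=C(CC=C(C)C)C#C1 | intermediate
17 | (2-{2-[3-chloro-6-methoxy-2-(methoxymethoxy)-4-methylphenyl]-1,3-dithian-2-yl}-4,6-bis(methoxymethoxy)-3-(3-methylbut-2-en-1-yl)phenyl)lithium (not isolated) | [Li]c1c(OCOC)cc(OCOC)c(CC=C(C)C)c1C1(SCCCS1)c1c(OC)cc(C)c(Cl)c1OCOC | intermediate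
18 | lithium (2-{2-[3-chloro-6-methoxy-2-(methoxymethoxy)-4-methylphenyl]-1,3-dithian-2-yl}-4,6-bis(methoxymethoxy)-3-(3-methylbut-2-en-1-yl)phenyl)(dimethylamino)methanolate (racemic, not isolated) | [Li]OC(N(C)C)c1c(OCOC)cc(OCOC)c(CC=C(C)C)c1C1(SCCCS1)c1c(OC)cc(C)c(Cl)c1OCOC | intermediate
19 | 2-{2-[3-chloro-6-methoxy-2-(methoxymethoxy)-4-methylphenyl]-1,3-dithian-2-yl}-4,6-bis(methoxymethoxy)-3-(3-methylbut-2-en-1-yl)benzaldehyde | COCOc1c(Cl)c(C)cc(OC)c1C1(SCCCS1)c1c(C=O)c(OCOC)cc(OCOC)c1CC=C(C)C | intermediate
20 | 2-[3-chloro-6-methoxy-2-(methoxymethoxy)-4-methylbenzoyl]-4,6-bis(methoxymethoxy)-3-(3-methylbut-2-en-1-yl)benzaldehyde | COCOc1c(Cl)c(C)cc(OC)c1C(=O)c1c(C=O)c(OCOC)cc(OCOC)c1CC=C(C)C | intermediate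
21 | pestalone F, 2-(3-chloro-2-hydroxy-6-methoxy-4-methylbenzoyl)-4,6-dihydroxy-3-(3-methylbut-2-en-1-yl)benzaldehyde | COc1cc(C)c(Cl)c(O)c1C(=O)c1c(C=O)c(O)cc(O)c1CC=C(C)C | target

## Step count and risks

Total: 10 steps. Longest linear sequence: 7 steps (steps 1, 2, 3, 4, 8, 9, 10); the ring B branch (steps 5, 6, 7) joins at step 8.

**Step 8 (key step, new method).** Three things are most likely to go wrong. The ortho-metalated triflate may undergo anionic thia-Fries migration of the triflyl group from oxygen to C2' instead of losing triflate. The hindered tertiary carbanion may add too slowly to the aryne carbon beside the prenyl group, so that amide addition, aryne self-reaction or metalation of the benzylic–allylic CH2 takes over. The carbanion may enter at C2' if sterics override the oxygen bias.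

The fallback uses only known reactions, gives up the aryne, and sets out from 12 and 2.
- Magnesium-mediated ortho-formylation of 12 (MgCl2, Et3N, paraformaldehyde) puts the formyl carbon on the only free ortho position of the phenol, giving 2-hydroxy-4,6-bis(methoxymethoxy)-3-(3-methylbut-2-en-1-yl)benzaldehyde F1.
- Triflation (PhNTf2, Et3N) gives 2-formyl-3,5-bis(methoxymethoxy)-6-(3-methylbut-2-en-1-yl)phenyl trifluoromethanesulfonate F2.
- Methoxycarbonylation (Pd(OAc)2, 1,3-bis(diphenylphosphino)propane, CO, MeOH, Et3N, through oxidative addition to zerovalent palladium) gives methyl 2-formyl-3,5-bis(methoxymethoxy)-6-(3-methylbut-2-en-1-yl)benzoate F3.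
- NaBH4 reduces the formyl group and the product closes onto the ester to give the phthalide 4,6-bis(methoxymethoxy)-7-(3-methylbut-2-en-1-yl)-2-benzofuran-1(3H)-one F4.
- On the ring A side, MOMCl and i-Pr2NEt convert 2 into 2-chloro-5-methoxy-1-(methoxymethoxy)-3-methylbenzene F5. n-BuLi with TMEDA lithiates F5 between its two oxygens to give [3-chloro-6-methoxy-2-(methoxymethoxy)-4-methylphenyl]lithium F6.
- F6 adds once to the lactone carbonyl of F4 and gives, after work-up, [3-chloro-6-methoxy-2-(methoxymethoxy)-4-methylphenyl][2-(hydroxymethyl)-3,5-bis(methoxymethoxy)-6-(3-methylbut-2-en-1-yl)phenyl]methanone F7, in equilibrium with its lactol.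
- MnO2 oxidation of the benzylic alcohol returns to the route at 20.

**Step 1.** Chlorination may go para to the hydroxyl or between the two oxygens, or run on to dichlorination, because three ring positions are activated. The fallback sets out from 1 and uses symmetry.
- O-Methylation (MeI, K2CO3) gives 1,3-dimethoxy-5-methylbenzene F8, whose two positions beside the methyl group are equivalent.
- N-Chlorosuccinimide gives 2-chloro-1,5-dimethoxy-3-methylbenzene F9.
- n-BuLi lithiates between the two methoxy groups to (3-chloro-2,6-dimethoxy-4-methylphenyl)lithium F10, and DMF gives 3-chloro-2,6-dimethoxy-4-methylbenzaldehyde F11.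
- BCl3, chelated to the carbonyl, cleaves the more crowded methoxy group (between Cl and CHO) and returns to the route at 4.

**Step 6.** O-Alkylation, C-alkylation at the carbon between the two OMOM groups and double prenylation can all erode the yield, since the phenoxide is ambident and the product is itself a phenol. The fallback sets out from 9.
- O-Allylation (allyl bromide, K2CO3) gives 1,3-bis(methoxymethoxy)-5-(prop-2-en-1-yloxy)benzene F12.
- Aromatic Claisen rearrangement (N,N-diethylaniline, 190 °C), regiospecific because both ortho positions are equivalent, gives 3,5-bis(methoxymethoxy)-2-(prop-2-en-1-yl)phenol F13.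
- Cross-metathesis with 2-methylbut-2-ene (second-generation Grubbs catalyst) returns to the route at 12.

**Step 9.** S-Methylation may be slow at the very crowded thioacetal. The thionium ion may also be captured by the neighbouring prenyl double bond (a five-membered cation–olefin closure) before water reaches it. The fallback sets out from 19 and gives the cation a better internal partner.
- NaBH4 reduces the aldehyde to (2-{2-[3-chloro-6-methoxy-2-(methoxymethoxy)-4-methylphenyl]-1,3-dithian-2-yl}-4,6-bis(methoxymethoxy)-3-(3-methylbut-2-en-1-yl)phenyl)methanol F14.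
- On treatment with MeI and CaCO3 the hydroxymethyl group of F14 traps the thionium ion as a five-membered cyclic acetal, which hydrolyses to the hydroxy ketone [3-chloro-6-methoxy-2-(methoxymethoxy)-4-methylphenyl][2-(hydroxymethyl)-3,5-bis(methoxymethoxy)-6-(3-methylbut-2-en-1-yl)phenyl]methanone F7.
- MnO2 returns to the route at 20.

**Step 10.** Protonation of the prenyl double bond with ring closure by the C5' phenol, or hydration of the alkene, may compete if cleavage of the C5' MOM ether (para to the formyl group, the slowest of the three) needs stronger acid. The fallback sets out from 20 and replaces Brønsted-acid hydrolysis by two Lewis-acid stages.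
- MgBr2·OEt2 removes, by chelation to the carbonyl oxygens, the two MOM groups ortho to ketone and aldehyde, giving 2-(3-chloro-2-hydroxy-6-methoxy-4-methylbenzoyl)-6-hydroxy-4-(methoxymethoxy)-3-(3-methylbut-2-en-1-yl)benzaldehyde F15.
- Me2BBr at −78 °C exchanges the last acetal for a bromomethyl ether, which is hydrolysed on NaHCO3 work-up, returning to the route at 21.

## Further compounds

F1 | step 8 | 2-hydroxy-4,6-bis(methoxymethoxy)-3-(3-methylbut-2-en-1-yl)benzaldehyde | COCOc1cc(OCOC)c(CC=C(C)C)c(O)c1C=O
F2 | step 8 | 2-formyl-3,5-bis(methoxymethoxy)-6-(3-methylbut-2-en-1-yl)phenyl trifluoromethanesulfonate | COCOc1cc(OCOC)c(CC=C(C)C)c(OS(=O)(=O)C(F)(F)F)c1C=O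
F3 | step 8 | methyl 2-formyl-3,5-bis(methoxymethoxy)-6-(3-methylbut-2-en-1-yl)benzoate | COCOc1cc(OCOC)c(CC=C(C)C)c(C(=O)OC)c1C=O
F4 | step 8 | 4,6-bis(methoxymethoxy)-7-(3-methylbut-2-en-1-yl)-2-benzofuran-1(3H)-one | O=C1OCc2c1c(CC=C(C)C)c(OCOC)cc2OCOC
F5 | step 8 | 2-chloro-5-methoxy-1-(methoxymethoxy)-3-methylbenzene | COCOc1cc(OC)cc(C)c1Cl
F6 | step 8 | [3-chloro-6-methoxy-2-(methoxymethoxy)-4-methylphenyl]lithium | [Li]c1c(OC)cc(C)c(Cl)c1OCOC
F7 | step 8 | [3-chloro-6-methoxy-2-(methoxymethoxy)-4-methylphenyl][2-(hydroxymethyl)-3,5-bis(methoxymethoxy)-6-(3-methylbut-2-en-1-yl)phenyl]methanone | COCOc1c(Cl)c(C)cc(OC)c1C(=O)c1c(CO)c(OCOC)cc(OCOC)c1CC=C(C)C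
F8 | step 1 | 1,3-dimethoxy-5-methylbenzene | COc1cc(C)cc(OC)c1
F9 | step 1 | 2-chloro-1,5-dimethoxy-3-methylbenzene | COc1cc(C)c(Cl)c(OC)c1
F10 | step 1 | (3-chloro-2,6-dimethoxy-4-methylphenyl)lithium | [Li]c1c(OC)cc(C)c(Cl)c1OC
F11 | step 1 | 3-chloro-2,6-dimethoxy-4-methylbenzaldehyde | COc1cc(C)c(Cl)c(OC)c1C=O
F12 | step 6 | 1,3-bis(methoxymethoxy)-5-(prop-2-en-1-yloxy)benzene | C=CCOc1cc(OCOC)cc(OCOC)c1
F13 | step 6 | 3,5-bis(methoxymethoxy)-2-(prop-2-en-1-yl)phenol | C=CCc1c(O)cc(OCOC)cc1OCOC
F14 | step 9 | (2-{2-[3-chloro-6-methoxy-2-(methoxymethoxy)-4-methylphenyl]-1,3-dithian-2-yl}-4,6-bis(methoxymethoxy)-3-(3-methylbut-2-en-1-yl)phenyl)methanol | COCOc1c(Cl)c(C)cc(OC)c1C1(SCCCS1)c1c(CO)c(OCOC)cc(OCOC)c1CC=C(C)C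
F15 | step 10 | 2-(3-chloro-2-hydroxy-6-methoxy-4-methylbenzoyl)-6-hydroxy-4-(methoxymethoxy)-3-(3-methylbut-2-en-1-yl)benzaldehyde | COCOc1cc(O)c(C=O)c(C(=O)c2c(OC)cc(C)c(Cl)c2O)c1CC=C(C)C
A1 | alternative 1 | methyl 4-[(tert-butyldimethylsilyl)oxy]-4-[3-chloro-6-methoxy-2-(methoxymethoxy)-4-methylphenyl]but-2-ynoate (racemic) | COC(=O)C#CC(O[Si](C)(C)C(C)(C)C)c1c(OC)cc(C)c(Cl)c1OCOC
A2 | alternative 1 | 1-methoxy-7-methyl-1,3-bis(trimethylsilyloxy)octa-1,3,6-triene | COC(O[Si](C)(C)C)=CC(O[Si](C)(C)C)=CCC=C(C)C
A3 | alternative 1 | methyl 2-{[(tert-butyldimethylsilyl)oxy][3-chloro-6-methoxy-2-(methoxymethoxy)-4-methylphenyl]methyl}-4,6-dihydroxy-3-(3-methylbut-2-en-1-yl)benzoate (racemic) | COC(=O)c1c(O)cc(O)c(CC=C(C)C)c1C(O[Si](C)(C)C(C)(C)C)c1c(OC)cc(C)c(Cl)c1OCOC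
A4 | alternative 2 | 4-chloro-3-(methoxymethoxy)-5-methyl-2-(trimethylsilyl)phenyl trifluoromethanesulfonate | COCOc1c(Cl)c(C)cc(OS(=O)(=O)C(F)(F)F)c1[Si](C)(C)C
A5 | alternative 2 | 2-(dimethoxymethyl)-3,5-bis(methoxymethoxy)-6-(3-methylbut-2-en-1-yl)benzoic acid | OC(=O)c1c(C(OC)OC)c(OCOC)cc(OCOC)c1CC=C(C)C
A6 | alternative 2 | [3-chloro-6-hydroxy-2-(methoxymethoxy)-4-methylphenyl][2-(dimethoxymethyl)-3,5-bis(methoxymethoxy)-6-(3-methylbut-2-en-1-yl)phenyl]methanone | COCOc1c(Cl)c(C)cc(O)c1C(=O)c1c(C(OC)OC)c(OCOC)cc(OCOC)c1CC=C(C)C
A7 | alternative 3 | 6-{5-[(tert-butyldimethylsilyl)oxy]-5-[3-chloro-6-methoxy-2-(methoxymethoxy)-4-methylphenyl]-3-(3-methylbut-2-en-1-yl)-2,4-dioxopentyl}-2,2-dimethyl-4H-1,3-dioxin-4-one (mixture of stereoisomers) | CC1(C)OC(=O)C=C(CC(=O)C(CC=C(C)C)C(=O)C(O[Si](C)(C)C(C)(C)C)c2c(OC)cc(C)c(Cl)c2OCOC)O1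
A8 | alternative 3 | 5-{[(tert-butyldimethylsilyl)oxy][3-chloro-6-methoxy-2-(methoxymethoxy)-4-methylphenyl]methyl}-7-hydroxy-2,2-dimethyl-6-(3-methylbut-2-en-1-yl)-4H-1,3-benzodioxin-4-one (racemic) | CC1(C)OC(=O)c2c(O1)cc(O)c(CC=C(C)C)c2C(O[Si](C)(C)C(C)(C)C)c1c(OC)cc(C)c(Cl)c1OCOC
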